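**Retrosynthetic overview**
1. 11 ⇒ seco-phenol 10: the C1–O bond is made last; acid protonates C14, H1α shifts to C10, and an ortho OH closes the benzoxepine onto C1 (sets C1 and C10).
2. 10 ⇒ C4–C7′ bond: the carbinol carbon C4 of spathulenol with its polarity reversed (tertiary alkyl radical, a carbanion equivalent, from the cesium oxalate) adds to the electrophilic o-quinone methide 9 made from 7 + 8 (sets C4 and C7′).
3. Spathulenol 4 ⇒ (+)-aromadendrene 1 by ozonolysis, C4–H hydroxylation and methylenation.
4. Ring order: the cyclopropane, the seven- and five-membered carbocycles come intact from 1 and the arene from 7; the only ring made is the seven-membered benzoxepine, formed last.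

Assumption: (+)-aromadendrene, 2,4-diformylphloroglucinol and isovaleraldehyde are bought; atoms are numbered as in aromadendrane (C1–C15), C7′ is the benzylic carbon, C1′–C6′ the arene, and β is the face of the CMe2 bridge.

**Step 1**
Reactants: 1 (+)-aromadendrene
Product: 3 4β-hydroxy-14-noraromadendran-10-one, via apoaromadendrone 2 (not isolated)
Conditions: O3/O2, EtOAc, −78 °C, then Me2S, 20 °C; crude ketone adsorbed on SiO2, O3, −78 → 20 °C
Reagents that add atoms: ozone, [O-][O+]=O
Why: Ozonolysis removes the exocyclic CH2 (C14) without touching the ring stereocentres, and ozone then inserts with retention into the most electron-rich accessible tertiary C–H (C4–H; C1–H is deactivated by the carbonyl, C5–H is shielded next to the cyclopropane, and cyclopropane C–H bonds are too strong), giving the 4β-carbinol; alkene ozonolysis followed by dry-ozonation C–H hydroxylation, the sequence known from the preparation of spathulenol.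

**Step 2**
Reactants: 3 4β-hydroxy-14-noraromadendran-10-one
Product: 4 (+)-spathulenol
Conditions: Ph3PCH3Br, KOtBu (3 equiv each), THF, 0 → 45 °C
Reagents that add atoms: methyltriphenylphosphonium bromide, C[P+](c1ccccc1)(c1ccccc1)c1ccccc1.[Br-]
Why: Wittig methylenation of the ketone restores the C10=C14 alkene that later serves as the cation precursor; addition of the salt-free ylide outruns enolisation toward C1, so H1α is kept and no new stereocentre is formed.

**Step 3**
Reactants: 4 (+)-spathulenol
Product: 6 cesium spathulenyl oxalate, via methyl oxalate ester 5 (not isolated)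
Conditions: ClC(O)CO2Me, Et3N, DMAP (cat.), CH2Cl2, 0 → 20 °C; then CsOH·H2O (1.0 equiv), THF/H2O, 20 °C
Reagents that add atoms: methyl chlorooxoacetate, COC(=O)C(Cl)=O; cesium hydroxide, [Cs+].[OH-]
Why: DMAP-catalysed acylation of the tertiary alcohol and mild saponification of the methyl ester give the bench-stable cesium alkyl oxalate, the standard precursor of a tertiary alkyl radical (Overman-type oxalate activation); C4 is not touched.

**Step 4**
Reactants: 6 cesium spathulenyl oxalate; 7 2,4-diformylphloroglucinol; 8 isovaleraldehyde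
Product: 10 4β-[(1R)-1-(3,5-diformyl-2,4,6-trihydroxyphenyl)-3-methylbutyl]aromadendr-10(14)-ene, via o-quinone methide 9 (not isolated)
Conditions: Ir[dF(CF3)ppy]2(dtbbpy)PF6 (2 mol%), NaOAc (20 mol%), DME/DMF 3:1, H2O (10 equiv), 456 nm LEDs, 35 °C, 8 added over 6 h
Reagents that add atoms: none
Why: Proposed new method: excited Ir[dF(CF3)ppy]2(dtbbpy)PF6 oxidises the oxalate, loss of two CO2 turns the carbinol carbon C4 (normally an acceptor) into a nucleophilic tertiary radical, a tertiary-carbanion equivalent, which adds to the electrophilic exocyclic carbon of o-quinone methide 9 (formed in situ by Knoevenagel condensation of 7 and 8), and the resulting aryloxyl radical is reduced to the phenoxide by the reduced photocatalyst, so two acceptor carbons are joined; the planar C4 radical is attacked on its β face, anti to the C5–C6 bond and cis to H5β (C7′ β, CH3 α), and C7′ is set in an open staggered transition state with H over the cyclopentane, the isobutyl group in the free sector between C3 and CH3 and the quinone methide ring next to C5, which gives the 7′R epimer with only modest expected preference (the 7′-epimer is removed by chromatography); the closest known reaction types are the photoredox Giese addition of tertiary alkyl cesium oxalates to Michael acceptors and radical conjugate addition to quinone methides.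

**Step 5**
Reactants: 10 4β-[(1R)-1-(3,5-diformyl-2,4,6-trihydroxyphenyl)-3-methylbutyl]aromadendr-10(14)-ene
Product: 11 target CNP0189833.2
Conditions: TfOH (5 mol%), HFIP/CH2Cl2 1:4, −40 → 0 °C
Reagents that add atoms: none
Why: Markovnikov protonation of C14 gives the tertiary C10 cation, the axial H1α migrates suprafacially to the α face of C10 (H10α, CH3-10 β), and the new C1 cation is captured on its β face, anti to the departed hydride, by an ortho phenol held there by the C4β tether (the two ortho OH groups are equivalent and the arene has no free carbon), closing the seven-membered ether with the cis 1β-O/5β-H fusion; this is a cationic alkene hydroalkoxylation with a Wagner–Meerwein 1,2-hydride shift, the laboratory counterpart of the hydride-shift path by which 1-oxygenated aromadendranes arise.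

**Compound list**
1 | (+)-aromadendrene (aromadendr-10(14)-ene; 1αH,5βH,4α-CH3) | C[C@@H]1CC[C@@H]2[C@@H]1[C@H]3[C@H](C3(C)C)CCC2=C | starting material
2 | apoaromadendrone (14-noraromadendran-10-one; 1αH,5βH) | C[C@@H]1CC[C@@H]2[C@@H]1[C@H]3[C@H](C3(C)C)CCC2=O | intermediate
3 | 4β-hydroxy-14-noraromadendran-10-one (1αH,5βH,4α-CH3) | C[C@]1(O)CC[C@@H]2[C@@H]1[C@H]3[C@H](C3(C)C)CCC2=O | intermediate
4 | (+)-spathulenol (4β-hydroxyaromadendr-10(14)-ene; 1αH,5βH) | C[C@]1(O)CC[C@@H]2[C@@H]1[C@H]3[C@H](C3(C)C)CCC2=C | intermediate
5 | spathulenyl methyl oxalate (4β-O-C(O)CO2Me) | C[C@]1(OC(=O)C(=O)OC)CC[C@@H]2[C@@H]1[C@H]3[C@H](C3(C)C)CCC2=C | intermediate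
6 | cesium spathulenyl oxalate (4β-O-C(O)CO2Cs) | C[C@]1(OC(=O)C(=O)[O-])CC[C@@H]2[C@@H]1[C@H]3[C@H](C3(C)C)CCC2=C.[Cs+] | intermediate
7 | 2,4-diformylphloroglucinol (2,4,6-trihydroxybenzene-1,3-dicarbaldehyde) | O=Cc1c(O)cc(O)c(C=O)c1O | starting material
8 | isovaleraldehyde (3-methylbutanal) | CC(C)CC=O | starting material
9 | o-quinone methide 2,4-dihydroxy-5-(3-methylbutylidene)-6-oxocyclohexa-1,3-diene-1,3-dicarbaldehyde | CC(C)CC=C1C(=O)C(C=O)=C(O)C(C=O)=C1O | intermediate
10 | 4β-[(1R)-1-(3,5-diformyl-2,4,6-trihydroxyphenyl)-3-methylbutyl]aromadendr-10(14)-ene (1αH,5βH,4α-CH3) | C[C@]1([C@@H](CC(C)C)c2c(O)c(C=O)c(O)c(C=O)c2O)CC[C@@H]2[C@@H]1[C@H]3[C@H](C3(C)C)CCC2=C | intermediate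
11 | target CNP0189833.2: aromadendrane bridged from C4 (β) to C1 (β) by the C7′H(isobutyl)–aryl–O unit; 1S,4R,5R,6R,7R,10S,7′R; 5βH, 10αH, CMe2 bridge β; arene with 2′,4′-OH and 3′,5′-CHO | CC(C)C[C@H]1c2c(O)c(C=O)c(O)c(C=O)c2O[C@]23CC[C@@]1(C)[C@H]2[C@H]1[C@@H](CC[C@@H]3C)C1(C)C | target

**Totals**
Total step count: 5. Longest linear sequence: 5 steps (1 → 3 → 4 → 6 → 10 → 11).

**Steps most likely to fail**

Step 4 is the weakest. The diastereoselectivity at C7′ rests on an open transition state and may be low. Quinone methide 9 can also undergo hetero-Diels–Alder addition to the C10=C14 alkene, and the phenoxides may quench the photocatalyst. The fallback sets out from 6 and comes back at 11, and it brings in the isobutyl group last, under control of the rigid ring. The same photoredox coupling is run with the parent o-quinone methide F1 (from 7 and paraformaldehyde), which has no prochiral carbon, and gives the benzyl adduct F2. TfOH/HFIP, as in step 5, closes it to the 7′-unsubstituted benzoxepine F3. DDQ dehydrogenates the p-hydroxybenzylic CH2 to the ring quinone methide F4. Methallyltrimethylsilane with BF3·OEt2 adds to C7′ from the less shielded face on the side of the one-carbon bridge C5 and gives the methallyl compound F5 with the 7′R configuration. H2 over (PPh3)3RhCl saturates the 1,1-disubstituted alkene and gives 11.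

Step 5 is next. Loss of a proton from the C10 cation and re-protonation can compete with the hydride shift and erode the configuration at C10 or C1. The fallback sets out from 10 and comes back at 11, and it sets C10 by hydrogenation instead of a hydride shift. Pd(OAc)2 with 1,4-benzoquinone in AcOH/CH2Cl2 activates the allylic C1–H as a π-allylpalladium unit (C1–C10–C14) bound on the α face. The ortho phenoxide attacks the tertiary terminus C1 from the β face and gives the exo-methylene benzoxepine F6. H2 over (PPh3)3RhCl then adds to the open α face of C10=C14 (the β face is blocked by the aryl ether and the CMe2 bridge) and gives 11 with H10α.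

Step 1 is third. The ozone C–H insertion may be low-yielding or unselective. The fallback sets out from 2 (isolated after the Me2S work-up) and comes back at 11, and it uses C4–H directly instead of a C4–O handle. MeMgBr/CeCl3 gives the C10 carbinol epiglobulol F7; its 10-epimer ionises to the same cation and need not be removed. (Bu4N)4[W10O32] under 390 nm light abstracts the remote tertiary C4–H, and the C4 radical is trapped by 9, made as in step 4, to give the carbinol adduct F8. TfOH/HFIP ionises the C10–OH, and the hydride shift and etherification of step 5 give 11.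

**Further compounds**
F1 | step 4 | parent o-quinone methide 2,4-dihydroxy-5-methylidene-6-oxocyclohexa-1,3-diene-1,3-dicarbaldehyde | C=C1C(=O)C(C=O)=C(O)C(C=O)=C1O
F2 | step 4 | 4β-(3,5-diformyl-2,4,6-trihydroxybenzyl)aromadendr-10(14)-ene (1αH,5βH,4α-CH3) | C[C@]1(Cc2c(O)c(C=O)c(O)c(C=O)c2O)CC[C@@H]2[C@@H]1[C@H]3[C@H](C3(C)C)CCC2=C
F3 | step 4 | 7′-unsubstituted benzoxepine (11 without the isobutyl group; 1S,4R,5R,6R,7R,10S) | C1c2c(O)c(C=O)c(O)c(C=O)c2O[C@]23CC[C@@]1(C)[C@H]2[C@H]1[C@@H](CC[C@@H]3C)C1(C)C
F4 | step 4 | ring quinone methide of F3 (C7′=C1′, C4′=O) | C1=C2C(O)=C(C=O)C(=O)C(C=O)=C2O[C@]34CC[C@@]1(C)[C@H]3[C@H]1[C@@H](CC[C@@H]4C)C1(C)C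
F5 | step 4 | 7′R-(2-methylallyl) analogue of 11 | C=C(C)C[C@H]1c2c(O)c(C=O)c(O)c(C=O)c2O[C@]23CC[C@@]1(C)[C@H]2[C@H]1[C@@H](CC[C@@H]3C)C1(C)C
F6 | step 5 | 10(14)-ene analogue of 11 (exo-methylene benzoxepine) | CC(C)C[C@H]1c2c(O)c(C=O)c(O)c(C=O)c2O[C@]23CC[C@@]1(C)[C@H]2[C@H]1[C@@H](CCC3=C)C1(C)C
F7 | step 1 | epiglobulol (aromadendran-10β-ol; 1αH,5βH) | C[C@@H]1CC[C@@H]2[C@@H]1[C@H]3[C@H](C3(C)C)CC[C@]2(C)O
F8 | step 1 | 4β-[(1R)-1-(3,5-diformyl-2,4,6-trihydroxyphenyl)-3-methylbutyl]aromadendran-10β-ol | C[C@]1([C@@H](CC(C)C)c2c(O)c(C=O)c(O)c(C=O)c2O)CC[C@@H]2[C@@H]1[C@H]3[C@H](C3(C)C)CC[C@]2(C)O
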